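**Retrosynthetic overview**
1. Last step: hydrogenolysis of the nonadeca-O-benzyl ether; all five ring types (A–E) are bought as benzenoid building blocks, none is built de novo.
2. A–O–B ether: Cu-catalysed arylation of the central phenol of ring B, which is unmasked from a benzaldehyde by Dakin oxidation.
3. B–O–C ethers: two-fold SNAr of the arm phenol (rings C–D–E) on 4-(benzyloxy)-2,6-difluorobenzaldehyde, where CHO serves as activator and as latent OH.
4. C–O–D ether: Ullmann coupling of the D–E phenol with 4-bromo-2,6-bis(benzyloxy)benzaldehyde, then Dakin oxidation.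
5. D–E biaryl bond (key step): intermolecular Michael addition of 1,3,5-tris(benzyloxy)benzene to 2,6-bis(benzyloxy)-1,4-benzoquinone. Order of joining: E–D, then C, then B, then A.

Assumption: the target has no stereocentre and no stereogenic axis (ring E is symmetric about the D–E bond), so it is one achiral compound and its SMILES carry no stereodescriptors.

**Route**

Step 1
Reactants: 1 phloroglucinol (benzene-1,3,5-triol)
Product: 2 benzene-1,3,5-triyl triacetate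
Conditions: Ac2O, pyridine, 0 °C to rt
Reagents that add atoms: acetic anhydride, CC(=O)OC(C)=O
Why: Exhaustive O-acylation (nucleophilic acyl substitution) gives a stable triester from which the phenoxides can be released gradually, which avoids the C-benzylation that free phloroglucinol suffers.

Step 2
Reactants: 2 benzene-1,3,5-triyl triacetate
Product: 3 1,3,5-tris(benzyloxy)benzene
Conditions: BnCl, NaH, DMF, 0 °C; H2O (3 equiv) added slowly; then rt
Reagents that add atoms: benzyl chloride, ClCc1ccccc1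
Why: NaOH formed in situ cleaves the acetates slowly and each phenoxide is trapped at once by excess benzyl chloride (Williamson ether synthesis), so O-alkylation outruns C-alkylation.

Step 3
Reactants: 3 1,3,5-tris(benzyloxy)benzene
Product: 5 2,4,6-tris(benzyloxy)benzaldehyde, via iminium chloride 4 (not isolated)
Conditions: POCl3, DMF, 0 °C to rt; then ice-water
Reagents that add atoms: N,N-dimethylformamide, CN(C)C=O; water, O
Why: Vilsmeier–Haack formylation of the threefold-symmetric, very electron-rich arene can give only one regioisomer, and the iminium group of 4 deactivates the ring against a second attack.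

Step 4
Reactants: 5 2,4,6-tris(benzyloxy)benzaldehyde
Product: 7 2,4,6-tris(benzyloxy)phenol, via aryl formate 6 (not isolated)
Conditions: mCPBA, CH2Cl2, 0 °C to rt; then Et3N (cat.), MeOH, rt
Reagents that add atoms: 3-chloroperoxybenzoic acid, OOC(=O)c1cccc(Cl)c1
Why: In this Dakin-type Baeyer–Villiger oxidation the aryl group carrying three ortho/para oxygen donors migrates in preference to hydride, and the formate is cleaved by mild methanolysis.

Step 5
Reactants: 7 2,4,6-tris(benzyloxy)phenol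
Product: 9 2,6-bis(benzyloxy)-1,4-benzoquinone, via hemiketal 8 (not isolated)
Conditions: PhI(OAc)2, MeCN/H2O (4:1), 0 °C
Reagents that add atoms: water, O
Why: Hypervalent-iodine oxidative dearomatisation of a p-alkoxyphenol lets water add at the para carbon, and hemiketal 8 collapses with loss of benzyl alcohol to the p-quinone.

Step 6 (key step)
Reactants: 9 2,6-bis(benzyloxy)-1,4-benzoquinone; 3 1,3,5-tris(benzyloxy)benzene
Product: 11 2,6-bis(benzyloxy)-3-[2,4,6-tris(benzyloxy)phenyl]benzene-1,4-diol, via Michael adduct 10 (not isolated)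
Conditions: Sc(OTf)3 (10 mol %), MeCN/CH2Cl2, 0 °C to rt, under argon; 9 added slowly to 3 (1.5 equiv)
Reagents that add atoms: none
Why: Sc(OTf)3 chelated between the C1 carbonyl and a flanking benzyloxy oxygen activates the cross-conjugated enone, whose only β-carbons (C3/C5, equivalent) are attacked by the arene acting as the tris-enol ether of cyclohexane-1,3,5-trione in a Mukaiyama-type Michael addition; tautomerisation of 10 aromatises both rings and erases its transient sp3 centre, so no stereocentre remains.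

Step 7
Reactants: 11 2,6-bis(benzyloxy)-3-[2,4,6-tris(benzyloxy)phenyl]benzene-1,4-diol
Product: 12 2,4,6-tris(benzyloxy)-3-[2,4,6-tris(benzyloxy)phenyl]phenol
Conditions: BnBr (1.05 equiv), K2CO3 (1.1 equiv), DMF, 0 °C to rt, under argon
Reagents that add atoms: benzyl bromide, BrCc1ccccc1
Why: The C4 hydroxyl is meta to both benzyloxy groups and has a free ortho position, so it is the more acidic and less shielded phenol and is alkylated first (Williamson ether synthesis), while the C1 hydroxyl sits hydrogen-bonded between two benzyloxy groups.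

Step 8
Reactants: 13 4-bromo-2,6-difluorobenzaldehyde
Product: 15 2,6-bis(benzyloxy)-4-bromobenzaldehyde, via monobenzyl ether 14 (not isolated)
Conditions: BnOH (2.2 equiv), NaH (2.2 equiv), THF, 0 °C to 50 °C
Reagents that add atoms: benzyl alcohol, OCc1ccccc1
Why: Both fluorides are ortho to the formyl group and are displaced by benzyloxide in two SNAr reactions, whereas bromide is a far poorer leaving group in SNAr and is kept.

Step 9
Reactants: 12 2,4,6-tris(benzyloxy)-3-[2,4,6-tris(benzyloxy)phenyl]phenol; 15 2,6-bis(benzyloxy)-4-bromobenzaldehyde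
Product: 16 2,6-bis(benzyloxy)-4-{2,4,6-tris(benzyloxy)-3-[2,4,6-tris(benzyloxy)phenyl]phenoxy}benzaldehyde
Conditions: CuI (10 mol %), picolinic acid (20 mol %), K3PO4 (2 equiv), DMSO, 90 °C, under argon
Reagents that add atoms: none
Why: Ullmann diaryl ether coupling under the picolinic acid protocol tolerates di-ortho-substituted phenols, and the bromide is unhindered and activated by the para formyl group.

Step 10
Reactants: 16 2,6-bis(benzyloxy)-4-{2,4,6-tris(benzyloxy)-3-[2,4,6-tris(benzyloxy)phenyl]phenoxy}benzaldehyde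
Product: 18 2,6-bis(benzyloxy)-4-{2,4,6-tris(benzyloxy)-3-[2,4,6-tris(benzyloxy)phenyl]phenoxy}phenol, via aryl formate 17 (not isolated)
Conditions: mCPBA, CH2Cl2, 0 °C to rt; then Et3N (cat.), MeOH, rt
Reagents that add atoms: 3-chloroperoxybenzoic acid, OOC(=O)c1cccc(Cl)c1
Why: Dakin-type Baeyer–Villiger oxidation again proceeds by migration of the 2,4,6-trioxygenated aryl group and unmasks the central phenol of ring C.

Step 11
Reactants: 19 2,6-difluoro-4-hydroxybenzaldehyde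
Product: 20 4-(benzyloxy)-2,6-difluorobenzaldehyde
Conditions: BnBr, K2CO3, DMF, rt
Reagents that add atoms: benzyl bromide, BrCc1ccccc1
Why: Williamson benzylation of an acidic para-formyl phenol is clean, and carbonate at rt does not touch the fluorides.

Step 12
Reactants: 20 4-(benzyloxy)-2,6-difluorobenzaldehyde; 18 2,6-bis(benzyloxy)-4-{2,4,6-tris(benzyloxy)-3-[2,4,6-tris(benzyloxy)phenyl]phenoxy}phenol
Product: 22 4-(benzyloxy)-2,6-bis(2,6-bis(benzyloxy)-4-{2,4,6-tris(benzyloxy)-3-[2,4,6-tris(benzyloxy)phenyl]phenoxy}phenoxy)benzaldehyde, via mono-aryl ether 21 (not isolated)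
Conditions: 18 (2.2 equiv), Cs2CO3 (2.5 equiv), DMSO, 80 °C then 120 °C, under argon
Reagents that add atoms: none
Why: Each fluoride is ortho to the formyl group and has a free neighbouring position, so the caesium phenoxide of 18 displaces both by SNAr, a reaction far less sensitive to nucleophile bulk than metal-catalysed coupling.

Step 13
Reactants: 22 4-(benzyloxy)-2,6-bis(2,6-bis(benzyloxy)-4-{2,4,6-tris(benzyloxy)-3-[2,4,6-tris(benzyloxy)phenyl]phenoxy}phenoxy)benzaldehyde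
Product: 24 4-(benzyloxy)-2,6-bis(2,6-bis(benzyloxy)-4-{2,4,6-tris(benzyloxy)-3-[2,4,6-tris(benzyloxy)phenyl]phenoxy}phenoxy)phenol, via aryl formate 23 (not isolated)
Conditions: mCPBA, CH2Cl2, 0 °C to rt; then Et3N (cat.), MeOH/THF, rt
Reagents that add atoms: 3-chloroperoxybenzoic acid, OOC(=O)c1cccc(Cl)c1
Why: The aldehyde carbon bears an aryl group with oxygen donors at both ortho positions and the para position, so Dakin-type Baeyer–Villiger aryl migration turns the activating group into the central ring B hydroxyl.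

Step 14
Reactants: 24 4-(benzyloxy)-2,6-bis(2,6-bis(benzyloxy)-4-{2,4,6-tris(benzyloxy)-3-[2,4,6-tris(benzyloxy)phenyl]phenoxy}phenoxy)phenol; 25 1-bromo-3,5-bis(benzyloxy)benzene
Product: 26 5-(benzyloxy)-2-[3,5-bis(benzyloxy)phenoxy]-1,3-bis(2,6-bis(benzyloxy)-4-{2,4,6-tris(benzyloxy)-3-[2,4,6-tris(benzyloxy)phenyl]phenoxy}phenoxy)benzene
Conditions: CuI (20 mol %), picolinic acid (40 mol %), K3PO4 (2 equiv), DMSO, 100 °C, under argon
Reagents that add atoms: none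
Why: Ullmann coupling pairs the hindered phenol with an aryl bromide that has no ortho substituent, the favourable combination for this protocol, and the inert atmosphere protects the electron-rich phenol from oxidation.

Step 15
Reactants: 26 5-(benzyloxy)-2-[3,5-bis(benzyloxy)phenoxy]-1,3-bis(2,6-bis(benzyloxy)-4-{2,4,6-tris(benzyloxy)-3-[2,4,6-tris(benzyloxy)phenyl]phenoxy}phenoxy)benzene
Product: 27 5-hydroxy-2-(3,5-dihydroxyphenoxy)-1,3-bis{2,6-dihydroxy-4-[2,4,6-trihydroxy-3-(2,4,6-trihydroxyphenyl)phenoxy]phenoxy}benzene (CNP0227063.0)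
Conditions: H2 (1 atm), Pd(OH)2/C, THF/MeOH (1:1), rt; filtered under argon
Reagents that add atoms: none
Why: Catalytic hydrogenolysis cleaves all nineteen benzylic C–O bonds under neutral conditions that leave diaryl ether and biaryl bonds untouched, and no stereocentre is involved.

**Compound list**

1 | phloroglucinol (benzene-1,3,5-triol) | Oc1cc(O)cc(O)c1 | starting material
2 | benzene-1,3,5-triyl triacetate | CC(=O)Oc1cc(OC(C)=O)cc(OC(C)=O)c1 | intermediate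
3 | 1,3,5-tris(benzyloxy)benzene | c1ccc(COc2cc(OCc3ccccc3)cc(OCc3ccccc3)c2)cc1 | intermediate
4 | dimethyl{[2,4,6-tris(benzyloxy)phenyl]methylidene}ammonium chloride (not isolated) | C[N+](C)=Cc1c(OCc2ccccc2)cc(OCc2ccccc2)cc1OCc1ccccc1.[Cl-] | intermediate
5 | 2,4,6-tris(benzyloxy)benzaldehyde | O=Cc1c(OCc2ccccc2)cc(OCc2ccccc2)cc1OCc1ccccc1 | intermediate
6 | 2,4,6-tris(benzyloxy)phenyl formate (not isolated) | O=COc1c(OCc2ccccc2)cc(OCc2ccccc2)cc1OCc1ccccc1 | intermediate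
7 | 2,4,6-tris(benzyloxy)phenol | Oc1c(OCc2ccccc2)cc(OCc2ccccc2)cc1OCc1ccccc1 | intermediate
8 | 2,4,6-tris(benzyloxy)-4-hydroxycyclohexa-2,5-dien-1-one (not isolated) | O=C1C(OCc2ccccc2)=CC(O)(OCc2ccccc2)C=C1OCc1ccccc1 | intermediate
9 | 2,6-bis(benzyloxy)-1,4-benzoquinone | O=C1C=C(OCc2ccccc2)C(=O)C(OCc2ccccc2)=C1 | intermediate
10 | 3,5-bis(benzyloxy)-4-hydroxy-6-[2,4,6-tris(benzyloxy)phenyl]cyclohexa-2,4-dien-1-one (racemic, transient, not isolated) | O=C1C=C(OCc2ccccc2)C(O)=C(OCc2ccccc2)C1c1c(OCc2ccccc2)cc(OCc2ccccc2)cc1OCc1ccccc1 | intermediate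
11 | 2,6-bis(benzyloxy)-3-[2,4,6-tris(benzyloxy)phenyl]benzene-1,4-diol | Oc1c(OCc2ccccc2)cc(O)c(-c2c(OCc3ccccc3)cc(OCc3ccccc3)cc2OCc2ccccc2)c1OCc1ccccc1 | intermediate
12 | 2,4,6-tris(benzyloxy)-3-[2,4,6-tris(benzyloxy)phenyl]phenol | Oc1c(OCc2ccccc2)cc(OCc2ccccc2)c(-c2c(OCc3ccccc3)cc(OCc3ccccc3)cc2OCc2ccccc2)c1OCc1ccccc1 | intermediate
13 | 4-bromo-2,6-difluorobenzaldehyde | O=Cc1c(F)cc(Br)cc1F | starting material
14 | 2-(benzyloxy)-4-bromo-6-fluorobenzaldehyde (not isolated) | O=Cc1c(F)cc(Br)cc1OCc1ccccc1 | intermediate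
15 | 2,6-bis(benzyloxy)-4-bromobenzaldehyde | O=Cc1c(OCc2ccccc2)cc(Br)cc1OCc1ccccc1 | intermediate
16 | 2,6-bis(benzyloxy)-4-{2,4,6-tris(benzyloxy)-3-[2,4,6-tris(benzyloxy)phenyl]phenoxy}benzaldehyde | O=Cc1c(OCc2ccccc2)cc(Oc2c(OCc3ccccc3)cc(OCc3ccccc3)c(-c3c(OCc4ccccc4)cc(OCc4ccccc4)cc3OCc3ccccc3)c2OCc2ccccc2)cc1OCc1ccccc1 | intermediate
17 | 2,6-bis(benzyloxy)-4-{2,4,6-tris(benzyloxy)-3-[2,4,6-tris(benzyloxy)phenyl]phenoxy}phenyl formate (not isolated) | O=COc1c(OCc2ccccc2)cc(Oc2c(OCc3ccccc3)cc(OCc3ccccc3)c(-c3c(OCc4ccccc4)cc(OCc4ccccc4)cc3OCc3ccccc3)c2OCc2ccccc2)cc1OCc1ccccc1 | intermediate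
18 | 2,6-bis(benzyloxy)-4-{2,4,6-tris(benzyloxy)-3-[2,4,6-tris(benzyloxy)phenyl]phenoxy}phenol (arm phenol, rings C–D–E) | Oc1c(OCc2ccccc2)cc(Oc2c(OCc3ccccc3)cc(OCc3ccccc3)c(-c3c(OCc4ccccc4)cc(OCc4ccccc4)cc3OCc3ccccc3)c2OCc2ccccc2)cc1OCc1ccccc1 | intermediate
19 | 2,6-difluoro-4-hydroxybenzaldehyde | O=Cc1c(F)cc(O)cc1F | starting material
20 | 4-(benzyloxy)-2,6-difluorobenzaldehyde | O=Cc1c(F)cc(OCc2ccccc2)cc1F | intermediate
21 | 4-(benzyloxy)-2-fluoro-6-(2,6-bis(benzyloxy)-4-{2,4,6-tris(benzyloxy)-3-[2,4,6-tris(benzyloxy)phenyl]phenoxy}phenoxy)benzaldehyde (not isolated) | O=Cc1c(F)cc(OCc2ccccc2)cc1Oc1c(OCc2ccccc2)cc(Oc2c(OCc3ccccc3)cc(OCc3ccccc3)c(-c3c(OCc4ccccc4)cc(OCc4ccccc4)cc3OCc3ccccc3)c2OCc2ccccc2)cc1OCc1ccccc1 | intermediate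
22 | 4-(benzyloxy)-2,6-bis(2,6-bis(benzyloxy)-4-{2,4,6-tris(benzyloxy)-3-[2,4,6-tris(benzyloxy)phenyl]phenoxy}phenoxy)benzaldehyde | O=Cc1c(Oc5c(OCc6ccccc6)cc(Oc6c(OCc7ccccc7)cc(OCc7ccccc7)c(-c7c(OCc8ccccc8)cc(OCc8ccccc8)cc7OCc7ccccc7)c6OCc6ccccc6)cc5OCc5ccccc5)cc(OCc2ccccc2)cc1Oc1c(OCc2ccccc2)cc(Oc2c(OCc3ccccc3)cc(OCc3ccccc3)c(-c3c(OCc4ccccc4)cc(OCc4ccccc4)cc3OCc3ccccc3)c2OCc2ccccc2)cc1OCc1ccccc1 | intermediate
23 | 4-(benzyloxy)-2,6-bis(2,6-bis(benzyloxy)-4-{2,4,6-tris(benzyloxy)-3-[2,4,6-tris(benzyloxy)phenyl]phenoxy}phenoxy)phenyl formate (not isolated) | O=COc1c(Oc5c(OCc6ccccc6)cc(Oc6c(OCc7ccccc7)cc(OCc7ccccc7)c(-c7c(OCc8ccccc8)cc(OCc8ccccc8)cc7OCc7ccccc7)c6OCc6ccccc6)cc5OCc5ccccc5)cc(OCc2ccccc2)cc1Oc1c(OCc2ccccc2)cc(Oc2c(OCc3ccccc3)cc(OCc3ccccc3)c(-c3c(OCc4ccccc4)cc(OCc4ccccc4)cc3OCc3ccccc3)c2OCc2ccccc2)cc1OCc1ccccc1 | intermediate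
24 | 4-(benzyloxy)-2,6-bis(2,6-bis(benzyloxy)-4-{2,4,6-tris(benzyloxy)-3-[2,4,6-tris(benzyloxy)phenyl]phenoxy}phenoxy)phenol | Oc1c(Oc5c(OCc6ccccc6)cc(Oc6c(OCc7ccccc7)cc(OCc7ccccc7)c(-c7c(OCc8ccccc8)cc(OCc8ccccc8)cc7OCc7ccccc7)c6OCc6ccccc6)cc5OCc5ccccc5)cc(OCc2ccccc2)cc1Oc1c(OCc2ccccc2)cc(Oc2c(OCc3ccccc3)cc(OCc3ccccc3)c(-c3c(OCc4ccccc4)cc(OCc4ccccc4)cc3OCc3ccccc3)c2OCc2ccccc2)cc1OCc1ccccc1 | intermediate
25 | 1-bromo-3,5-bis(benzyloxy)benzene | Brc1cc(OCc2ccccc2)cc(OCc2ccccc2)c1 | starting material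
26 | 5-(benzyloxy)-2-[3,5-bis(benzyloxy)phenoxy]-1,3-bis(2,6-bis(benzyloxy)-4-{2,4,6-tris(benzyloxy)-3-[2,4,6-tris(benzyloxy)phenyl]phenoxy}phenoxy)benzene (nonadeca-O-benzyl ether of the target) | C(c1ccccc1)Oc1cc(OCc2ccccc2)cc(c1)Oc1c(Oc5c(OCc6ccccc6)cc(Oc6c(OCc7ccccc7)cc(OCc7ccccc7)c(-c7c(OCc8ccccc8)cc(OCc8ccccc8)cc7OCc7ccccc7)c6OCc6ccccc6)cc5OCc5ccccc5)cc(OCc2ccccc2)cc1Oc1c(OCc2ccccc2)cc(Oc2c(OCc3ccccc3)cc(OCc3ccccc3)c(-c3c(OCc4ccccc4)cc(OCc4ccccc4)cc3OCc3ccccc3)c2OCc2ccccc2)cc1OCc1ccccc1 | intermediate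
27 | 5-hydroxy-2-(3,5-dihydroxyphenoxy)-1,3-bis{2,6-dihydroxy-4-[2,4,6-trihydroxy-3-(2,4,6-trihydroxyphenyl)phenoxy]phenoxy}benzene (CNP0227063.0) | Oc1cc(O)cc(Oc2c(Oc3c(O)cc(Oc4c(O)cc(O)c(-c5c(O)cc(O)cc5O)c4O)cc3O)cc(O)cc2Oc2c(O)cc(Oc3c(O)cc(O)c(-c4c(O)cc(O)cc4O)c3O)cc2O)c1 | target

**Totals**

Total step count: 15.
Longest linear sequence: 13 steps (steps 1–7, 9, 10, 12, 13, 14, 15, from 1 to 27).

**Steps most likely to fail**

Step 6. The quinone is deactivated by two donor groups, and the arene may instead attack a benzyloxy-bearing carbon with loss of benzyl alcohol. Redox exchange between 11 and 9 can also lead to a second arylation; a dithionite wash returns any aryl quinone to 11. The fallback builds the D–E bond by cross-coupling; it sets out from 3 and 5 and comes back at 12, so it also bypasses step 7. Arene 3 is brominated (NBS, CH2Cl2, 0 °C) to 2-bromo-1,3,5-tris(benzyloxy)benzene F1. Bromine–lithium exchange (n-BuLi, THF, −78 °C) gives 2,4,6-tris(benzyloxy)phenyllithium F2, which is quenched with B(OiPr)3 and aqueous HCl to give 2,4,6-tris(benzyloxy)phenylboronic acid F3. Aldehyde 5 is brominated (NBS, MeCN, rt) to 3-bromo-2,4,6-tris(benzyloxy)benzaldehyde F4. Suzuki–Miyaura coupling of F3 with F4 (Pd(OAc)2, SPhos, K3PO4, toluene/H2O, 100 °C) gives 2,4,6-tris(benzyloxy)-3-[2,4,6-tris(benzyloxy)phenyl]benzaldehyde F5. Dakin oxidation (mCPBA, CH2Cl2; then Et3N, MeOH) through 2,4,6-tris(benzyloxy)-3-[2,4,6-tris(benzyloxy)phenyl]phenyl formate F6 gives 12.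

Step 7. The monobenzylation may not discriminate the two hydroxyls well enough. The fallback protects both and frees one; it sets out from 11 and comes back at 12. Acetylation (Ac2O, pyridine) gives 2,6-bis(benzyloxy)-3-[2,4,6-tris(benzyloxy)phenyl]benzene-1,4-diyl diacetate F7. Aminolysis with one equivalent of pyrrolidine (CH2Cl2, 0 °C) removes the less shielded C4 acetate, whose phenoxide is also the better leaving group, to give 2,6-bis(benzyloxy)-4-hydroxy-3-[2,4,6-tris(benzyloxy)phenyl]phenyl acetate F8. Neutral Mitsunobu benzylation (BnOH, PPh3, DIAD, THF) gives 2,4,6-tris(benzyloxy)-3-[2,4,6-tris(benzyloxy)phenyl]phenyl acetate F9, and methanolysis (K2CO3, MeOH) gives 12.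

Step 14. The hydroxyl of 24 sits between two very bulky aryloxy groups and may resist Cu-catalysed arylation. The fallback installs ring A before the arms; it sets out from 18 and comes back at 26, bypassing 20 to 24. Commercial 4-(benzyloxy)phenol is dibrominated (NBS, 2.1 equiv, i-Pr2NH cat., CH2Cl2) to 4-(benzyloxy)-2,6-dibromophenol F10. Chan–Lam coupling with commercial 3,5-bis(benzyloxy)phenylboronic acid (Cu(OAc)2, pyridine, 4 Å molecular sieves, CH2Cl2, air, rt) gives 5-(benzyloxy)-2-[3,5-bis(benzyloxy)phenoxy]-1,3-dibromobenzene F11. Two-fold Ullmann coupling with arm phenol 18 (CuI, 2,2,6,6-tetramethylheptane-3,5-dione, Cs2CO3, NMP, 120 °C) proceeds through 5-(benzyloxy)-2-[3,5-bis(benzyloxy)phenoxy]-1-bromo-3-(2,6-bis(benzyloxy)-4-{2,4,6-tris(benzyloxy)-3-[2,4,6-tris(benzyloxy)phenyl]phenoxy}phenoxy)benzene F12 and gives 26.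

**Further compounds**

F1 | step 6 | 2-bromo-1,3,5-tris(benzyloxy)benzene | Brc1c(OCc2ccccc2)cc(OCc2ccccc2)cc1OCc1ccccc1
F2 | step 6 | 2,4,6-tris(benzyloxy)phenyllithium | [Li]c1c(OCc2ccccc2)cc(OCc2ccccc2)cc1OCc1ccccc1
F3 | step 6 | 2,4,6-tris(benzyloxy)phenylboronic acid | OB(O)c1c(OCc2ccccc2)cc(OCc2ccccc2)cc1OCc1ccccc1
F4 | step 6 | 3-bromo-2,4,6-tris(benzyloxy)benzaldehyde | O=Cc1c(OCc2ccccc2)cc(OCc2ccccc2)c(Br)c1OCc1ccccc1
F5 | step 6 | 2,4,6-tris(benzyloxy)-3-[2,4,6-tris(benzyloxy)phenyl]benzaldehyde | O=Cc1c(OCc2ccccc2)cc(OCc2ccccc2)c(-c2c(OCc3ccccc3)cc(OCc3ccccc3)cc2OCc2ccccc2)c1OCc1ccccc1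
F6 | step 6 | 2,4,6-tris(benzyloxy)-3-[2,4,6-tris(benzyloxy)phenyl]phenyl formate | O=COc1c(OCc2ccccc2)cc(OCc2ccccc2)c(-c2c(OCc3ccccc3)cc(OCc3ccccc3)cc2OCc2ccccc2)c1OCc1ccccc1
F7 | step 7 | 2,6-bis(benzyloxy)-3-[2,4,6-tris(benzyloxy)phenyl]benzene-1,4-diyl diacetate | CC(=O)Oc1c(OCc2ccccc2)cc(OC(C)=O)c(-c2c(OCc3ccccc3)cc(OCc3ccccc3)cc2OCc2ccccc2)c1OCc1ccccc1
F8 | step 7 | 2,6-bis(benzyloxy)-4-hydroxy-3-[2,4,6-tris(benzyloxy)phenyl]phenyl acetate | CC(=O)Oc1c(OCc2ccccc2)cc(O)c(-c2c(OCc3ccccc3)cc(OCc3ccccc3)cc2OCc2ccccc2)c1OCc1ccccc1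
F9 | step 7 | 2,4,6-tris(benzyloxy)-3-[2,4,6-tris(benzyloxy)phenyl]phenyl acetate | CC(=O)Oc1c(OCc2ccccc2)cc(OCc2ccccc2)c(-c2c(OCc3ccccc3)cc(OCc3ccccc3)cc2OCc2ccccc2)c1OCc1ccccc1
F10 | step 14 | 4-(benzyloxy)-2,6-dibromophenol | Oc1c(Br)cc(OCc2ccccc2)cc1Br
F11 | step 14 | 5-(benzyloxy)-2-[3,5-bis(benzyloxy)phenoxy]-1,3-dibromobenzene | Brc1cc(OCc2ccccc2)cc(Br)c1Oc1cc(OCc2ccccc2)cc(OCc2ccccc2)c1
F12 | step 14 | 5-(benzyloxy)-2-[3,5-bis(benzyloxy)phenoxy]-1-bromo-3-(2,6-bis(benzyloxy)-4-{2,4,6-tris(benzyloxy)-3-[2,4,6-tris(benzyloxy)phenyl]phenoxy}phenoxy)benzene | Brc1cc(OCc2ccccc2)cc(Oc5c(OCc6ccccc6)cc(Oc6c(OCc7ccccc7)cc(OCc7ccccc7)c(-c7c(OCc8ccccc8)cc(OCc8ccccc8)cc7OCc7ccccc7)c6OCc6ccccc6)cc5OCc5ccccc5)c1Oc1cc(OCc2ccccc2)cc(OCc2ccccc2)c1
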